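**Retrosynthetic overview**
- Target ⇒ O-methylation of the two enolic OH groups of the 2,5-dihydroxy-3,6-bis(indolyl)-1,4-benzoquinone (last step, as in the biosynthesis).
- Quinone ring ⇒ head-to-tail double Claisen (crossed Claisen, then Dieckmann) of two different indol-3-ylpyruvate units, the non-enzymatic counterpart of the indolepyruvate dimerisation that builds the asterriquinone core: indole-3-pyruvic acid activated as its acyl imidazolide plus ethyl (7-prenylindol-3-yl)pyruvate.
- Ethyl (7-prenylindol-3-yl)pyruvate ⇒ α-oximino ester ⇒ 7-prenylindole plus the nitrosoalkene from ethyl 3-bromo-2-(hydroxyimino)propanoate.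
- 7-Prenylindole ⇒ 7-bromoindole plus prenyl bromide.
- Ring order: both indole rings are bought; the quinone ring is the only ring made and is formed in the penultimate step.

Assumption: the target has no stereocentre and no stereogenic double bond, so it is one achiral compound and no step has to control configuration; ethyl 3-bromo-2-(hydroxyimino)propanoate is taken as a catalogue reagent.

**Step 1**
Reactants: 1 7-bromo-1H-indole; 2 1-bromo-3-methylbut-2-ene (prenyl bromide)
Product: 4 7-(3-methylbut-2-en-1-yl)-1H-indole, via potassium 7-lithioindol-1-ide 3 (not isolated)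
Conditions: KH, THF, 0 °C; t-BuLi (2.0 equiv), −78 °C; 2 (1.0 equiv), −78 °C → rt; H2O
Reagents that add atoms: 1-bromo-3-methylbut-2-ene (compound 2), CC(C)=CCBr
Why: KH masks the N–H as the potassium indolide, t-BuLi then effects bromine–lithium exchange at C7 (the second equivalent destroys t-BuBr), and the aryllithium attacks the primary carbon of prenyl bromide (halogen–metal exchange followed by SN2 alkylation) to give the linear prenyl group; one equivalent of electrophile at −78 °C keeps N-alkylation low, and no stereocentre is formed.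

**Step 2**
Reactants: 4 7-(3-methylbut-2-en-1-yl)-1H-indole; 5 ethyl 3-bromo-2-(hydroxyimino)propanoate
Product: 7 ethyl (2E)-2-(hydroxyimino)-3-[7-(3-methylbut-2-en-1-yl)-1H-indol-3-yl]propanoate, via ethyl 2-nitrosoprop-2-enoate 6 (not isolated)
Conditions: Na2CO3 (solid, excess), CH2Cl2, rt, 20 h; 5 (1.3 equiv) added in portions
Reagents that add atoms: ethyl 3-bromo-2-(hydroxyimino)propanoate (compound 5), CCOC(=O)C(CBr)=NO
Why: Na2CO3 dehydrobrominates 5 to the transient nitrosoalkene 6, which the enamine-like C2=C3 bond of the indole traps at C3 (nitrosoalkene conjugate alkylation of indoles, formally hetero-Diels–Alder then ring-opening) far faster than the isolated prenyl olefin can react; this installs the whole pyruvate chain with the ketone masked as an oxime whose geometry is immaterial.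

**Step 3**
Reactants: 7 ethyl (2E)-2-(hydroxyimino)-3-[7-(3-methylbut-2-en-1-yl)-1H-indol-3-yl]propanoate
Product: 9 ethyl 3-[7-(3-methylbut-2-en-1-yl)-1H-indol-3-yl]-2-oxopropanoate, via imino ester 8 (not isolated)
Conditions: TiCl3 (aq. HCl solution, 2.5 equiv), NH4OAc, THF/H2O, 0 °C → rt, Ar
Reagents that add atoms: water, O
Why: trivalent titanium cleaves the N–O bond reductively and the N-unsubstituted imine 8 hydrolyses at once in the acetate buffer to the α-keto ester (reductive deoximation), under near-neutral conditions that spare the indole, ester and prenyl olefin; 9 is largely its Z-enol and is used promptly under argon.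

**Step 4**
Reactants: 9 ethyl 3-[7-(3-methylbut-2-en-1-yl)-1H-indol-3-yl]-2-oxopropanoate; 10 3-(1H-indol-3-yl)-2-oxopropanoic acid (indole-3-pyruvic acid)
Product: 13 2,5-dihydroxy-3-(1H-indol-3-yl)-6-[7-(3-methylbut-2-en-1-yl)-1H-indol-3-yl]cyclohexa-2,5-diene-1,4-dione, via acyl imidazolide 11 (not isolated), via open-chain trioxohexanoate 12 (not isolated)
Conditions: 10 (3 equiv), CDI (3 equiv), THF, 0 °C → rt, 1 h; then 9 (1 equiv), MgCl2 (4 equiv), Et3N (8 equiv), MeCN, 0 °C → rt; then NaOEt (8 equiv), EtOH, 50 °C; 1 M HCl; all under Ar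
Reagents that add atoms: none
Why: Proposed new method: a non-enzymatic version of the thioester-driven head-to-tail joining of two indolepyruvate units, in which CDI turns 10 into acyl imidazolide 11 (a thioester surrogate), the chelated magnesium enolate of 9 is C-acylated at its benzylic carbon by 11 to give 12 (crossed Claisen; closest precedent the Masamune–Brooks/Rathke acylation of magnesium enolates by acyl imidazolides), and ethoxide then drives the 6-(enolendo)-exo-trig Dieckmann closure of the second enolate carbon onto the ethyl ester, pulled irreversibly by formation of the doubly vinylogous dicarboxylate of 13 (closest precedent the alkoxide-induced rearrangement of grevillin-type pyrandiones to 2,5-diaryl-3,6-dihydroxybenzoquinones, which runs through the same acyclic keto ester enolate). Cross-selectivity rests on only 10 being activated: the unactivated ester 9 cannot condense with itself and is consumed by excess 11; any O-acylated enol ester or pyrandione is funnelled to the same quinone by imidazole and ethoxide; the only quinone by-product, the unprenylated homodimer from surplus 10, is removed by reversed-phase chromatography; no stereocentre is formed.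

**Step 5**
Reactants: 13 2,5-dihydroxy-3-(1H-indol-3-yl)-6-[7-(3-methylbut-2-en-1-yl)-1H-indol-3-yl]cyclohexa-2,5-diene-1,4-dione; 14 (trimethylsilyl)diazomethane
Product: 15 3-(1H-indol-3-yl)-2,5-dimethoxy-6-[7-(3-methylbut-2-en-1-yl)-1H-indol-3-yl]cyclohexa-2,5-diene-1,4-dione (target)
Conditions: TMSCHN2 (2.5 equiv), MeOH/toluene 1:4, 0 °C → rt
Reagents that add atoms: (trimethylsilyl)diazomethane (compound 14), C[Si](C)(C)C=[N+]=[N-]
Why: the two enolic OH groups are vinylogous carboxylic acids and are O-methylated by the diazoalkane (diazomethane-type esterification) to the favoured 2,5-dimethoxy-para-quinone, while the far less acidic indole N–H groups and the prenyl olefin do not react.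

**Compound list**
1 | 7-bromo-1H-indole | Brc1cccc2cc[nH]c12 | starting material
2 | 1-bromo-3-methylbut-2-ene (prenyl bromide) | CC(C)=CCBr | starting material
3 | potassium 7-lithioindol-1-ide | [Li]c1cccc2cc[n-]c12.[K+] | intermediate (not isolated)
4 | 7-(3-methylbut-2-en-1-yl)-1H-indole | CC(C)=CCc1cccc2cc[nH]c12 | intermediate
5 | ethyl 3-bromo-2-(hydroxyimino)propanoate (oxime geometry not defined, immaterial) | CCOC(=O)C(CBr)=NO | starting material
6 | ethyl 2-nitrosoprop-2-enoate | CCOC(=O)C(=C)N=O | intermediate (not isolated)
7 | ethyl (2E)-2-(hydroxyimino)-3-[7-(3-methylbut-2-en-1-yl)-1H-indol-3-yl]propanoate | CCOC(=O)/C(Cc1c[nH]c2c(CC=C(C)C)cccc12)=N/O | intermediate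
8 | ethyl 2-imino-3-[7-(3-methylbut-2-en-1-yl)-1H-indol-3-yl]propanoate | CCOC(=O)C(=N)Cc1c[nH]c2c(CC=C(C)C)cccc12 | intermediate (not isolated)
9 | ethyl 3-[7-(3-methylbut-2-en-1-yl)-1H-indol-3-yl]-2-oxopropanoate (keto form drawn; mainly Z-enol) | CCOC(=O)C(=O)Cc1c[nH]c2c(CC=C(C)C)cccc12 | intermediate
10 | 3-(1H-indol-3-yl)-2-oxopropanoic acid (indole-3-pyruvic acid) | OC(=O)C(=O)Cc1c[nH]c2ccccc12 | starting material
11 | 1-(1H-imidazol-1-yl)-3-(1H-indol-3-yl)propane-1,2-dione | O=C(Cc1c[nH]c2ccccc12)C(=O)n1ccnc1 | intermediate (not isolated)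
12 | ethyl 6-(1H-indol-3-yl)-3-[7-(3-methylbut-2-en-1-yl)-1H-indol-3-yl]-2,4,5-trioxohexanoate (keto form drawn; enolised, C3 configurationally labile) | CCOC(=O)C(=O)C(C(=O)C(=O)Cc1c[nH]c2ccccc12)c1c[nH]c2c(CC=C(C)C)cccc12 | intermediate (not isolated)
13 | 2,5-dihydroxy-3-(1H-indol-3-yl)-6-[7-(3-methylbut-2-en-1-yl)-1H-indol-3-yl]cyclohexa-2,5-diene-1,4-dione | OC1=C(c2c[nH]c3ccccc23)C(=O)C(O)=C(c2c[nH]c3c(CC=C(C)C)cccc23)C1=O | intermediate
14 | (trimethylsilyl)diazomethane | C[Si](C)(C)C=[N+]=[N-] | starting material
15 | 3-(1H-indol-3-yl)-2,5-dimethoxy-6-[7-(3-methylbut-2-en-1-yl)-1H-indol-3-yl]cyclohexa-2,5-diene-1,4-dione | COC1=C(c2c[nH]c3ccccc23)C(=O)C(OC)=C(c2c[nH]c3c(CC=C(C)C)cccc23)C1=O | target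

**Step count**
Total steps: 5. Longest linear sequence: 5 (1 → 4 → 7 → 9 → 13 → 15).

**Steps most likely to fail, with fallbacks**

Step 4 (crossed Claisen–Dieckmann). The risks are self-condensation of the enolisable acyl imidazolide and attack of the enolate of 9 on the ketone of 11 (aldol, then lactonisation to an isotetronic acid, the usual non-enzymatic fate of arylpyruvates). The fallback changes the acyl donor to one with a masked ketone and no acidic C–H. It sets out from 10: acetalisation of its enol–acid form with 2,2-dimethoxypropane and catalytic pyridinium p-toluenesulfonate gives (Z)-5-(1H-indol-3-ylmethylidene)-2,2-dimethyl-1,3-dioxolan-4-one F1. Adding F1 to the preformed lithium enolate of 9 (LiHMDS, THF, −78 °C → rt) opens the activated lactone by acyl substitution, expels acetone and unveils the second enolate as 12. NaOEt in EtOH then closes 12, and the route is rejoined at 13.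

Step 3 (deoximation to an air-sensitive, enolised keto ester). The risks are incomplete N–O reduction and oxidative cleavage of the enol. The fallback avoids the oxime altogether and sets out from 4: Yb(OTf)3-catalysed Friedel–Crafts opening of ethyl oxirane-2-carboxylate at its CH2 terminus by indole C3 gives racemic ethyl 2-hydroxy-3-[7-(3-methylbut-2-en-1-yl)-1H-indol-3-yl]propanoate F2. Dess–Martin periodinane oxidation of the secondary alcohol (NaHCO3, CH2Cl2) returns to the route at 9.

Step 1 (prenylation via the dianion). The risks are N-prenylation, SN2' attack giving the reverse-prenyl isomer, and simple protonation to indole. The fallback inverts the polarity of the coupling and sets out from 1: Miyaura borylation (bis(pinacolato)diboron, KOAc, PdCl2(dppf), dioxane, 90 °C) gives 7-(4,4,5,5-tetramethyl-1,3,2-dioxaborolan-2-yl)-1H-indole F3. Pd(PPh3)4-catalysed allylic cross-coupling of F3 with 2 (K2CO3, THF/H2O) goes through a π-prenyl palladium intermediate that is arylated at its unhindered terminus, and returns to the route at 4.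

**Further compounds**
F1 | step 4 | (Z)-5-(1H-indol-3-ylmethylidene)-2,2-dimethyl-1,3-dioxolan-4-one | CC1(C)OC(=O)/C(=C/c2c[nH]c3ccccc23)O1
F2 | step 3 | ethyl 2-hydroxy-3-[7-(3-methylbut-2-en-1-yl)-1H-indol-3-yl]propanoate (racemic) | CCOC(=O)C(O)Cc1c[nH]c2c(CC=C(C)C)cccc12
F3 | step 1 | 7-(4,4,5,5-tetramethyl-1,3,2-dioxaborolan-2-yl)-1H-indole | CC1(C)OB(OC1(C)C)c1cccc2cc[nH]c12
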